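The benzene ring of the indole is disconnected at C5–C6, back to a pyrrole that carries a bromoethynyl group on C2 and a vinyl group on C3 (2-(bromoethynyl)-1-tosyl-3-vinylpyrrole). The feature exploited is that the benzene ring bears one substituent only, bromine on C7 beside the ring-fusion carbon C7a: this is where a 1,2-bromine shift delivers the halogen when the alkyne becomes a metal vinylidene. In a single AuCl-catalysed operation the bromine moves from C6 to C7, the C5–C6 bond forms and the ring aromatizes, with no oxidant. Detosylation and C3/C2 dibromination of the pyrrole ring then finish 2,3,7-tribromoindole.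

Key step: step 5

Assumptions: 3-bromo-1H-pyrrole-2-carbaldehyde is taken as commercially available. Indole numbering is used for the atoms of the ring being built, also in the pyrrole precursors: pyrrole C2 and C3 become C7a and C3a, the alkyne carbons become C7 and C6, and the vinyl carbons become C4 and C5. The N-tosyl group is kept on the precursor because a sulfonyl group, unlike a carbamate, has no carbonyl oxygen that could cyclize onto the activated alkyne.

Step 1
Reactants: 1 3-bromo-1H-pyrrole-2-carbaldehyde; 2 4-toluenesulfonyl chloride
Product: 4 3-bromo-1-tosyl-1H-pyrrole-2-carbaldehyde, via sodium 3-bromo-2-formylpyrrol-1-ide 3 (not isolated)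
Conditions: NaH (1.2 equiv), THF, 0 °C; then TsCl, 0 °C to rt
Reagents that add atoms: 4-toluenesulfonyl chloride, Cc1ccc(cc1)S(=O)(=O)Cl
Why: NaH deprotonates the acidic N–H of the 2-formylpyrrole and the resulting anion 3 is sulfonylated on nitrogen by TsCl (N-sulfonylation of a pyrrolide), which protects nitrogen and makes the ring electron-poor for the steps that follow.

Step 2
Reactants: 4 3-bromo-1-tosyl-1H-pyrrole-2-carbaldehyde; 5 potassium vinyltrifluoroborate
Product: 6 1-tosyl-3-vinyl-1H-pyrrole-2-carbaldehyde
Conditions: CH2=CHBF3K, PdCl2(dppf)·CH2Cl2 (3 mol %), Et3N (3 equiv), n-PrOH/H2O 9:1, 80 °C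
Reagents that add atoms: potassium vinyltrifluoroborate, C=C[B-](F)(F)F.[K+]
Why: Suzuki–Miyaura coupling of the trifluoroborate at the C3 bromide, whose oxidative addition is eased by the ortho formyl and N-sulfonyl groups, with an amine base too weak to cleave the N–S bond.

Step 3
Reactants: 6 1-tosyl-3-vinyl-1H-pyrrole-2-carbaldehyde; 7 carbon tetrabromide
Product: 8 2-(2,2-dibromovinyl)-1-tosyl-3-vinyl-1H-pyrrole
Conditions: CBr4 (2 equiv), PPh3 (4 equiv), CH2Cl2, 0 °C
Reagents that add atoms: carbon tetrabromide, BrC(Br)(Br)Br
Why: Ramirez dibromo-olefination, the first stage of the Corey–Fuchs sequence: Ph3P=CBr2 made in the flask from PPh3 and CBr4 converts the aldehyde into the 1,1-dibromoalkene by Wittig reaction under neutral conditions that leave the vinyl and sulfonyl groups alone.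

Step 4
Reactants: 8 2-(2,2-dibromovinyl)-1-tosyl-3-vinyl-1H-pyrrole
Product: 9 2-(bromoethynyl)-1-tosyl-3-vinyl-1H-pyrrole
Conditions: DBU (2.5 equiv), DMSO, 15–20 °C
Reagents that add atoms: none
Why: Anti E2 dehydrobromination of the aryl-type 1,1-dibromoalkene by the non-nucleophilic amidine base in DMSO should stop at the 1-bromoalkyne, and the mild, alkoxide-free conditions should spare the N-tosyl group.

Step 5
Reactants: 9 2-(bromoethynyl)-1-tosyl-3-vinyl-1H-pyrrole
Product: 11 7-bromo-1-tosyl-1H-indole, via AuCl bromovinylidene 10 (not isolated)
Conditions: AuCl (10 mol %), toluene, 80 °C, dark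
Reagents that add atoms: none
Why: Proposed new method: AuCl coordinates the bromoalkyne of 9 and a 1,2-bromine shift turns it into the AuCl bromovinylidene 10, in which bromine sits on C7 and the electrophilic carbene carbon is C6; the terminal vinyl carbon C5 adds to C6, and loss of a proton from C5 with protodeauration at C6 delivers the arene, no oxidant being needed because 9 and 11 are isomers. The closest known reaction type is the AuCl- or W(CO)5(thf)-catalysed cycloisomerization of ortho-(haloethynyl)styrenes and 2-(haloethynyl)biaryls to 1-halonaphthalenes and halophenanthrenes through metal halovinylidenes; what is new is that the central double bond of the dienyne is the C2–C3 bond of a pyrrole. The one ring that closes, the benzene ring of the indole, closes 6-endo with respect to the former alkyne, formally a six-electron electrocyclization of the triene C5=C4–C3a=C7a–C7=C6, and the pyrrole ring holds the central alkene cis so that C5 and C6 are within reach. No stereocentre is created. The selectivity required is that bromine migration precedes C–C bond formation (direct 6-endo attack would give the 6-bromo isomer and 5-exo attack a five-membered ring): AuCl is chosen because it favours the vinylidene manifold over plain π-activation, and the N-tosyl group lowers the nucleophilicity of the pyrrole and its vinyl group so that direct attack on the π-complex is slow. The sulfonyl group also offers no nucleophilic site that could trap the activated alkyne, and nitrogen itself is blocked.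

Step 6
Reactants: 11 7-bromo-1-tosyl-1H-indole
Product: 12 7-bromo-1H-indole
Conditions: Cs2CO3 (3 equiv), THF/MeOH 2:1, rt to 40 °C
Reagents that add atoms: none
Why: Nucleophilic N-desulfonylation: methoxide generated by Cs2CO3 attacks sulfur and expels the indolide, a cleavage that the electron-withdrawing and peri-crowding C7 bromine should make easier and that leaves the aryl bromide untouched.

Step 7
Reactants: 12 7-bromo-1H-indole; 13 N-bromosuccinimide
Product: 15 2,3,7-tribromo-1H-indole, via 3,7-dibromo-1H-indole 14 (not isolated)
Conditions: NBS (2.05 equiv), THF, −78 °C to rt, dark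
Reagents that add atoms: N-bromosuccinimide, O=C1CCC(=O)N1Br
Why: Electrophilic aromatic bromination of the pyrrole ring of the indole, first at the most nucleophilic C3 to give 14 and then at C2 (by way of C3 attack and 1,2-bromine shift), while the benzene ring, deactivated by the C7 bromine, should not compete under cold anhydrous conditions.

Compound list
1 | 3-bromo-1H-pyrrole-2-carbaldehyde | O=Cc1[nH]ccc1Br | starting material
2 | 4-toluenesulfonyl chloride | Cc1ccc(cc1)S(=O)(=O)Cl | starting material
3 | sodium 3-bromo-2-formylpyrrol-1-ide | O=Cc1[n-]ccc1Br.[Na+] | intermediate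
4 | 3-bromo-1-tosyl-1H-pyrrole-2-carbaldehyde | Cc1ccc(cc1)S(=O)(=O)n1ccc(Br)c1C=O | intermediate
5 | potassium vinyltrifluoroborate | C=C[B-](F)(F)F.[K+] | starting material
6 | 1-tosyl-3-vinyl-1H-pyrrole-2-carbaldehyde | Cc1ccc(cc1)S(=O)(=O)n1ccc(C=C)c1C=O | intermediate
7 | carbon tetrabromide | BrC(Br)(Br)Br | starting material
8 | 2-(2,2-dibromovinyl)-1-tosyl-3-vinyl-1H-pyrrole | Cc1ccc(cc1)S(=O)(=O)n1ccc(C=C)c1C=C(Br)Br | intermediate
9 | 2-(bromoethynyl)-1-tosyl-3-vinyl-1H-pyrrole | Cc1ccc(cc1)S(=O)(=O)n1ccc(C=C)c1C#CBr | intermediate
10 | AuCl bromovinylidene, chloro[2-bromo-2-(1-tosyl-3-vinyl-1H-pyrrol-2-yl)ethenylidene]gold | Cc1ccc(cc1)S(=O)(=O)n1ccc(C=C)c1C(Br)=C=[Au]Cl | intermediate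
11 | 7-bromo-1-tosyl-1H-indole | Cc1ccc(cc1)S(=O)(=O)n1ccc2cccc(Br)c21 | intermediate
12 | 7-bromo-1H-indole | Brc1cccc2cc[nH]c12 | intermediate
13 | N-bromosuccinimide | O=C1CCC(=O)N1Br | starting material
14 | 3,7-dibromo-1H-indole | Brc1c[nH]c2c(Br)cccc12 | intermediate
15 | 2,3,7-tribromo-1H-indole | Brc1[nH]c2c(Br)cccc2c1Br | target

Total step count: 7. Longest linear sequence: 7 steps (from compound 1).

Steps most likely to fail

1. Step 5 (proposed new method).
- What may go wrong: the vinyl group may attack the gold-bound alkyne before the bromine has migrated, which would close the ring with the halogen on the wrong carbon or close a five-membered ring. The heteroaryl dienyne may also oligomerize on the Lewis acid, and crowding between the migrating bromine and the N-sulfonyl group may slow vinylidene formation.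
- Fallback: known chemistry, setting out from compound 9 and coming back at compound 11. The bromine is placed on C7 by a separate addition instead of a metal-mediated shift.
- Pd(OAc)2-catalysed hydrobromination of the bromoalkyne with LiBr in AcOH at rt is an established route from 1-haloalkynes to (Z)-1,2-dihaloalkenes, with the incoming bromide on the aryl-bearing carbon. It should give 2-[(Z)-1,2-dibromovinyl]-1-tosyl-3-vinyl-1H-pyrrole F1.
- Heating F1 in 1,2-dichlorobenzene at about 160 °C over solid NaHCO3 should bring about the thermal disrotatory six-electron electrocyclization of the 2,3-dialkenylpyrrole. This forms the same C5–C6 bond and gives racemic 6,7-dibromo-1-tosyl-5,6-dihydro-1H-indole F2.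
- F2 should lose HBr across C5–C6 under the reaction conditions and aromatize to compound 11.

2. Step 7.
- What may go wrong: the second bromination may be diverted into over-oxidation of the electron-rich pyrrole ring (hydrolysis of a 3,3-dibromoindolenine by traces of water). Substitution may spill onto the benzene ring, or the free N–H dihaloindole may decompose during purification.
- Fallback: setting out from compound 11 and coming back at compound 15. All halogens are installed while nitrogen is still sulfonylated, and the N–H is released last.
- Br2 in CH2Cl2 at 0 °C to rt should brominate C3 to give 3,7-dibromo-1-tosyl-1H-indole F3.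
- LiN(i-Pr)2 in THF at −78 °C should deprotonate C2, the standard directed lithiation of N-sulfonylindoles, to give 3,7-dibromo-2-lithio-1-tosyl-1H-indole F4.
- Quenching F4 cold with BrCCl2CCl2Br should give 2,3,7-tribromo-1-tosyl-1H-indole F5.
- Cs2CO3 in THF/MeOH at rt should then remove the sulfonyl group from F5 to give compound 15.

3. Step 4.
- What may go wrong: the base may attack the N-sulfonyl group, it may add to the electrophilic bromoalkyne, or the elimination may stall.
- Fallback: setting out from compound 6 and coming back at compound 9. The alkyne is made first and brominated afterwards.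
- Homologation of the aldehyde with Me3SiCHN2 and LiN(i-Pr)2 in THF, −78 °C to rt (Colvin rearrangement), should give 2-ethynyl-1-tosyl-3-vinyl-1H-pyrrole F6 without any alkoxide.
- NBS with catalytic AgNO3 in acetone at rt should then brominate the terminal alkyne of F6 to give compound 9.

Further compounds
F1 | step 5 | 2-[(Z)-1,2-dibromovinyl]-1-tosyl-3-vinyl-1H-pyrrole | Cc1ccc(cc1)S(=O)(=O)n1ccc(C=C)c1/C(Br)=C/Br
F2 | step 5 | 6,7-dibromo-1-tosyl-5,6-dihydro-1H-indole (racemic) | Cc1ccc(cc1)S(=O)(=O)N1C=CC2=CCC(Br)C(Br)=C12
F3 | step 7 | 3,7-dibromo-1-tosyl-1H-indole | Cc1ccc(cc1)S(=O)(=O)n1cc(Br)c2cccc(Br)c21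
F4 | step 7 | 3,7-dibromo-2-lithio-1-tosyl-1H-indole | Cc1ccc(cc1)S(=O)(=O)n1c([Li])c(Br)c2cccc(Br)c21
F5 | step 7 | 2,3,7-tribromo-1-tosyl-1H-indole | Cc1ccc(cc1)S(=O)(=O)n1c(Br)c(Br)c2cccc(Br)c21
F6 | step 4 | 2-ethynyl-1-tosyl-3-vinyl-1H-pyrrole | Cc1ccc(cc1)S(=O)(=O)n1ccc(C=C)c1C#C
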